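The leftover I cared about was substrate: how much of it, held how, would still stand when my colleague took over the bench. These were the flasks and the questions.

common to all: substrate 0.33 M; reagent 2.00 equiv; time 3.0 min
- south: temperature 65 °C
- north: temperature 80 °C
- north-east: at 50 °C until 50 s, from then on at 80 °C
- north-west: temperature 50 °C

- the best flask by amount of target, in percent of the substrate charged; "all alike" if 1.5 percentage points covers them all (south / north / north-east / north-west / all alike)
- amount of target at the end, in percent of the substrate charged, south
- amount of target at the end, in percent of the substrate charged, north
- amount of target at the end, in percent of the substrate charged, north-east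
- amount of target at the end, in percent of the substrate charged, north-west

- the list of constants is for 50 °C, to be carried to other temperatures by the activation energies and enthalpies
- in a conversion other conformer counts as not yet reacted

    substrate ⇌ other conformer (K1 = 1.1, k1 = 0.0029 s⁻¹, Ea1 = 83.0 kJ mol⁻¹, ΔH1 = 4.00 kJ mol⁻¹)
    substrate + reagent ⇌ target (K2 = 6.5 L mol⁻¹, k2 = 0.0063 L mol⁻¹ s⁻¹, Ea2 = 82.0 kJ mol⁻¹, ΔH2 = −64.0 kJ mol⁻¹)
    reagent + other conformer → isomer of the product (k3 = 0.25 L mol⁻¹ s⁻¹, Ea3 = 66.0 kJ mol⁻¹)
    reagent ⇌ dormant form (K4 = 1.1, k4 = 0.13 s⁻¹, Ea4 = 76.0 kJ mol⁻¹, ΔH4 = −8.00 kJ mol⁻¹)
    target → over-reaction product (k5 = 3.9 × 10⁻⁴ s⁻¹, Ea5 = 99.0 kJ mol⁻¹)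
    (constants at 50 °C)

I followed one molecule in the north flask. Target there fell back at 0.0980 s⁻¹, a life far shorter than the run, so substrate and target formed one pool, a pre-equilibrium. Once one equivalent of reagent had gone into product, the rest shared itself with dormant form, leaving 0.178 M free. With the binding constant down to 0.859 L mol⁻¹, the holding ratio, target over substrate at balance, was 0.153. My molecule had two exits from the pool. As substrate it could slip to other conformer at 0.0400 s⁻¹, and a molecule that became other conformer then had a 91.8 % chance of being trapped as isomer of the product. As target it could go on to over-reaction product at 0.008922 s⁻¹. So I defined the drain of the pool: the slipping rate times the trapping chance, plus the going-on rate times the holding ratio, the sum divided by one plus the holding ratio, 0.0330 s⁻¹.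

Over the north run the drain left a pool of 0.262 %, of which 0.0347 % was target. In the north-east flask I let substrate leak at the cold rate until the change, then applied the drain, which gave a pool of 1.18 % and 0.157 % target.

My note said: leave the north-west flask at 50 °C. Target there lived 17.2 min against fall-back, longer than the run, so I counted no pool in that flask. The making rate gave a ceiling of 35.6 %, and I expected less than that, yet more than north.

The forecast gave 9.5 % south, 0.06 % north, 0.22 % north-east and 19.3 % north-west, with north-west best, on the ground that “The target therefore drains back through substrate into the isomer.”

The flasks gave 10.1 % south, 0.0536 % north, 0.238 % north-east and 18.9 % north-west, so north-west stood highest.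

In north-east the relaxation half-life of the binding step was 0.102 min at the end, short against the run. North ended with substrate plus target at 0.321 % against my pool of 0.262 %. For the north-east flask read at 80 s, I started from the pool at 50 s and applied the drain unchanged, which gave 32.4 %. The reading was 33.3 %.

(The numbers of this flask were set for the occasion; no experiment stands behind them.)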